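The partner is the leftover I can set aside first. It is charged at 4.00 times the substrate, so in violet, reckoning one turn per substrate and one more partner held by each catalyst, I expect about 60.5% of it to stay. What I watch instead is target meeting substrate.

in all of them: substrate 0.11 M; partner 0.440 M; time 8.0 min
- grey: free catalyst 16 mM
- teal: free catalyst 32 mM
- violet: free catalyst 64 mM

    partner + free catalyst ⇌ catalyst intermediate A (K1 = 6.9 M⁻¹, k1 = 9.9 M⁻¹ s⁻¹)
    catalyst intermediate A ⇌ catalyst intermediate B (K2 = 18, k2 = 1.2 s⁻¹)
    substrate + catalyst intermediate B ⇌ catalyst intermediate C (K3 = 17 M⁻¹, k3 = 1.3 M⁻¹ s⁻¹)
    catalyst intermediate C → free catalyst + target (k4 = 12 s⁻¹)
    substrate + target → side product (k5 = 0.67 M⁻¹ s⁻¹)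
    2 catalyst intermediate A → spent catalyst (k6 = 0.049 M⁻¹ s⁻¹)

- percentages count the substrate that a species holds: one side product counts as two
- a step written with two of one species runs at k times the square of its concentration and takes two of it each time
- run time (grey): 8.0 min

- which of these there is most of at the end, counted by the substrate in it, grey (substrate / side product / catalyst intermediate C / target)
- which of these there is most of at the end, counted by the substrate in it, teal (substrate / side product / catalyst intermediate C / target)
- which of these there is most of at the end, counted by the substrate in it, violet (substrate / side product / catalyst intermediate C / target)
- final amount of the leader among these, as a percentage of the substrate charged, in grey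
- final amount of the leader among these, as a percentage of the substrate charged, in teal
- final amount of the leader among these, as a percentage of the substrate charged, in violet

**First instants.** Free catalyst binds partner at 4.36 s⁻¹, and catalyst intermediate A becomes B with a forward half-life of 0.58 s. Catalyst intermediate B takes substrate at 0.143 s⁻¹, far slower than catalyst intermediate C clears at 12 s⁻¹. Catalyst intermediate C falls back at only 0.0765 s⁻¹, much slower than it goes on, so it stays small and nearly all of it delivers target. Catalyst intermediate B is the resting state. With every form carrying the same flow, its share b of the catalyst starts at 0.783.

**Middle.** Let x be target as a fraction of the substrate charge. The target-making step and the side step both carry substrate as a factor, so substrate cancels from their ratio. Target is made as fast as it is used at one fraction: the constant of substrate binding times b times the catalyst charge, over the side-step constant times the substrate charge. As substrate thins, b climbs towards 0.931, so I use the mean, 0.857. In grey that fraction is 0.242, and I call it the target ceiling a.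

**End.** Substrate's half-life by the catalyst's step alone in grey, which holds less catalyst than teal and violet, is about 0.648 min, short against the 8.0 min allowed, so I reckon the whole charge consumed. Each target lost takes a second substrate, so the turns per substrate charged are n = (1 + x)/2. Integrating gives x = a(1 − exp(−n/a)). Since n contains x, I start from n = 0.7 and put each answer back in:

| Flask | Ceiling a | First round | Second round | Third round |
|---|---|---|---|---|
| grey | 0.242 | 0.229 | 0.223 | 0.223 |
| teal | 0.484 | 0.370 | 0.366 | 0.366 |
| violet | 0.968 | 0.498 | 0.521 | 0.527 |

The rest of the charge sits in side product, so I commit to side product at 0.777 in grey and 0.634 in teal, and to target at 0.527 in violet.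

The forecast names side product at 77.3% in grey, side product at 63.2% in teal and target at 52.7% in violet, on the ground that “the catalyst rests mainly as intermediate B”. Its leaders are mine; its grey and teal figures sit slightly below mine.

The flasks end with side product at 77.4% in grey, side product at 63.2% in teal and target at 52.8% in violet, with substrate at 0% in violet.

The side step creates the ceiling: taken away, target in grey goes from 22.6% to >99.9%. In the neighbour flask charged with 0.080 M of free catalyst, the ceiling is 1.21, and two rounds from violet's answer give 0.577. That flask ends with target leading at 57.8%.

The rate constants are invented; what happens was integrated by code.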